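(The runs come from a simulation for substances that don't exist; noise was put on by code.)

The decision is to reckon this flask by the fraction left and not by the fraction made.

| flask | starting material | capture agent | protic impurity | remark | time |
|---|---|---|---|---|---|
| delta | 1.1 M | 0.080 M | 0.080 M | run made earlier |  |
| alpha | 1.8 M | 0.080 M | 0.080 M | run made earlier |  |
| flask | 0.80 M | 0.0800 M | 0.0800 M |  | 15 d |

| run | time / d | intermediate A / % | target / % |
|---|---|---|---|
| delta | 0.417 | 34.6 | 1.5 |
| delta | 0.625 | 44.1 | 0 |
| delta | 1.25 | 59.7 | 2.1 |
| delta | 2.08 | 60.0 | 4.6 |
| delta | 3.00 | 55.8 | 10.8 |
| delta | 5.00 | 40.2 | 18.6 |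
| delta | 10.0 | 13.5 | 37.6 |
| alpha | 0.417 | 34.7 | 0.2 |
| alpha | 0.625 | 47.4 | 0.1 |
| alpha | 1.25 | 60.7 | 1.2 |
| alpha | 2.08 | 64.5 | 4.4 |
| alpha | 3.00 | 57.7 | 7.0 |
| alpha | 5.00 | 41.6 | 21.5 |
| alpha | 10.0 | 16.4 | 40.1 |

(scatter of a reading: 1 percentage point)

1. when, up to 15 d, the flask holds most intermediate A
2. the amount of intermediate A, in percent of the starting material charged, at that time
3. the first time at which intermediate A reaches 41%, in the same percent

- the numbers in the tables scatter by 1 percentage point (one standard deviation)

Assume that the protic impurity destroys starting material mole for mole, early in the run. With less impurity than starting material, the impurity is then the limiting reagent of that loss. With 0.0800 M of impurity on 0.80 M of starting material, the flask has f = 90.0%, the fraction of the charge left over from that loss: one minus the ratio of the two charges. It is taken here as a factor on the height of the curve, with the times unchanged.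

Delta has f = 92.7% and alpha 95.6%. Both runs show their highest reading at 2.08 d: 60.0% in delta and 64.5% in alpha. Dividing each by its f gives Y, the peak per surviving charge: 64.7% and 67.5%. These readings now differ by 2.8 percentage points, less than the raw 4.5 points. Anything else that thins the peak, capture agent included, stays inside Y, taken as equal in the runs and the flask. Their mean, 66.1%, times the flask's f gives this reckoning's estimate of 59.5% for the flask, with its peak taken to lie between 1.25 d and 3.00 d, the readings on either side of the highest one in the runs. In the flask the level 41% means 45.6% of the surviving charge, and interpolating between the first two divided readings, averaged over both runs, puts it at 0.572 d.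

The forecast, holding that “the capture agent and impurity are eating A”, gives 57.5% at 1.8 d and the level at 0.55 d. On the height it lies 2 points below this reckoning's estimate.

The flask holds its most intermediate A, 59.2%, at 1.71 d, and reaches the level at 0.569 d.

    intermediate A + capture agent → trapped intermediate (k = 0.0510 /M/h)
    intermediate B → target (k = 0.0160 /h)
    starting material + protic impurity → quenched substrate (k = 1.70 /M/h)
    intermediate B → side product (k = 0.0120 /h)
    intermediate A → intermediate B (k = 0.00780 /h)
    starting material → intermediate A (k = 0.0500 /h)

At that best time quenched substrate stands at 10.0% of the charge, and one minus f is 10.0%. The same flask with 0.32 M of starting material has f = 75.0%, so Y gives 49.6%, and that flask's best is 48.6%.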